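**Assumptions:** The target is the cis-(5S,8R) isomer, as the SMILES encodes. Methyl (R)-glycidate and methyl 2-methoxy-3-oxobutanoate are taken as catalogue chemicals. The route is a paper design; none of it has been run.

## Retrosynthetic overview

1. The N-methoxy-4-pyridone comes from the matching γ-pyrone 15 by O→N exchange with MeONH2.
2. The γ-pyrone ring is formed by a [4+2] hetero-Diels–Alder between methoxy(acetyl)ketene (from 14) and the regiodefined silyl enol ether 13. This makes C4–C4a and O1–C8a.
3. Enol ether 13 comes from (R)-6-methoxycyclohex-2-enone 10 by chelation-controlled Cu-catalysed 1,4-addition of octyl; C8 directs C5.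
4. Enone 10 comes from methyl (R)-glycidate 1 (C8 purchased) by allyl opening, O-methylation, vinyl ketone formation and RCM.
5. Ring order: carbocycle first (RCM), then the heterocycle ([4+2]), then the ring-atom swap O→N.

## Route

**Step 1**
Reactants: 1 methyl (R)-glycidate; 2 allylmagnesium bromide
Product: 3 methyl (2R)-2-hydroxyhex-5-enoate
Conditions: CuI (10 mol %), THF, −78 → −40 °C, Grignard added slowly to 1/CuI
Reagents that add atoms: allylmagnesium bromide, C=CC[Mg]Br
Why: Cu-catalysed SN2 opening of the glycidic ester at the unsubstituted C3 leaves the purchased C2 stereocentre untouched (future C8); low temperature and Cu keep the ester from competing.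

**Step 2**
Reactants: 3; 4 iodomethane
Product: 5 methyl (2R)-2-methoxyhex-5-enoate
Conditions: MeI, Ag2O, MeCN, rt, dark
Reagents that add atoms: iodomethane, CI
Why: Neutral Purdie methylation of the α-hydroxy ester avoids enolisation, so there is no epimerisation.

**Step 3**
Reactants: 5; 6 N,O-dimethylhydroxylamine hydrochloride
Product: 7 (2R)-N,2-dimethoxy-N-methylhex-5-enamide
Conditions: MeNHOMe·HCl, i-PrMgCl, THF, −20 → 0 °C
Reagents that add atoms: N,O-dimethylhydroxylamine hydrochloride, CNOC.Cl
Why: Direct ester-to-Weinreb-amide aminolysis by the magnesium amide; α-alkoxy esters survive this without racemisation.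

**Step 4**
Reactants: 7; 8 vinylmagnesium bromide
Product: 9 (4R)-4-methoxyocta-1,7-dien-3-one
Conditions: vinylMgBr, THF, −78 → 0 °C; inverse quench into cold 1 M HCl
Reagents that add atoms: vinylmagnesium bromide, C=C[Mg]Br
Why: Weinreb ketone synthesis stops at the vinyl ketone through the stable chelate; the acidic inverse quench prevents aza-Michael addition of the liberated amine.

**Step 5**
Reactants: 9
Product: 10 (6R)-6-methoxycyclohex-2-en-1-one
Conditions: Grubbs II (2 mol %), CH2Cl2 (0.01 M), 40 °C
Reagents that add atoms: none
Why: Ring-closing metathesis of the enone/terminal alkene pair gives the six-membered enone with loss of ethylene under neutral conditions that do not touch the α-methoxy stereocentre.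

**Step 6**
Reactants: 10; 11 n-octylmagnesium bromide; 12 TBSOTf
Product: 13 tert-butyl{[(3S,6R)-6-methoxy-3-octylcyclohex-1-en-1-yl]oxy}dimethylsilane
Conditions: n-C8H17MgBr, CuBr·SMe2 (10 mol %), Et2O/THF, −78 → −40 °C; then TBSOTf, Et3N, −40 → 0 °C
Reagents that add atoms: n-octylmagnesium bromide, CCCCCCCC[Mg]Br; tert-butyldimethylsilyl triflate, CC(C)(C)[Si](C)(C)OS(=O)(=O)C(F)(F)F
Why: In this Cu-catalysed conjugate addition, Mg chelation of C=O and the α′-OMe should hold the OMe pseudo-equatorial, so stereoelectronically preferred axial attack at C3 gives the 3,6-cis adduct (new C5 set by C8); the selectivity is predicted, not precedented, and any trans isomer is removed at 15. O-silylation traps the enolate regiospecifically as the C8a=C4a enol ether.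

**Step 7**
Reactants: 13; 14 methyl 2-methoxy-3-oxobutanoate
Product: 15 (5S,8R)-3,8-dimethoxy-2-methyl-5-octyl-5,6,7,8-tetrahydro-4H-chromen-4-one
Conditions: 14 (3 equiv), mesitylene, 150 °C, N2 sweep/4 Å MS (−MeOH); then TsOH·H2O (cat.), PhMe, 60 °C
Reagents that add atoms: methyl 2-methoxy-3-oxobutanoate, COC(C(C)=O)C(=O)OC
Why: Thermal loss of MeOH from the enolised β-keto ester gives methoxy(acetyl)ketene, which adds as an oxa-diene to the silyl enol ether in a hetero-Diels–Alder (nucleophilic C4a to the ketene carbon, acetyl O to C8a); acid-promoted loss of TBSOH aromatises to the γ-pyrone without touching C5 or C8.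

**Step 8**
Reactants: 15; 16 O-methylhydroxylamine hydrochloride
Product: 17 Waltherione K, (5S,8R)-1,3,8-trimethoxy-2-methyl-5-octyl-5,6,7,8-tetrahydroquinolin-4(1H)-one
Conditions: MeONH2·HCl (5 equiv), pyridine/EtOH, 90 °C, sealed tube
Reagents that add atoms: O-methylhydroxylamine hydrochloride, CON.Cl
Why: 4-Pyranone-to-4-pyridone exchange (conjugate addition, ring opening, ring closure, −H2O) installs N–OMe directly; the ring-opened intermediate sits as the β-diketone enol, so C8–H is not activated and the stereocentres are retained.

## Compound list

1 | methyl (R)-glycidate | COC(=O)[C@H]1CO1 | starting material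
2 | allylmagnesium bromide | C=CC[Mg]Br | starting material
3 | methyl (2R)-2-hydroxyhex-5-enoate | COC(=O)[C@H](O)CCC=C | intermediate
4 | iodomethane | CI | starting material
5 | methyl (2R)-2-methoxyhex-5-enoate | COC(=O)[C@H](OC)CCC=C | intermediate
6 | N,O-dimethylhydroxylamine hydrochloride | CNOC.Cl | starting material
7 | (2R)-N,2-dimethoxy-N-methylhex-5-enamide | CON(C)C(=O)[C@H](OC)CCC=C | intermediate
8 | vinylmagnesium bromide | C=C[Mg]Br | starting material
9 | (4R)-4-methoxyocta-1,7-dien-3-one | C=CC(=O)[C@H](OC)CCC=C | intermediate
10 | (6R)-6-methoxycyclohex-2-en-1-one | O=C1C=CCC[C@H]1OC | intermediate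
11 | n-octylmagnesium bromide | CCCCCCCC[Mg]Br | starting material
12 | tert-butyldimethylsilyl triflate | CC(C)(C)[Si](C)(C)OS(=O)(=O)C(F)(F)F | starting material
13 | tert-butyl{[(3S,6R)-6-methoxy-3-octylcyclohex-1-en-1-yl]oxy}dimethylsilane | CCCCCCCC[C@H]1CC[C@@H](OC)C(O[Si](C)(C)C(C)(C)C)=C1 | intermediate
14 | methyl 2-methoxy-3-oxobutanoate | COC(C(C)=O)C(=O)OC | starting material
15 | (5S,8R)-3,8-dimethoxy-2-methyl-5-octyl-5,6,7,8-tetrahydro-4H-chromen-4-one | CCCCCCCC[C@H]1CC[C@@H](OC)c2c1c(=O)c(OC)c(C)o2 | intermediate
16 | O-methylhydroxylamine hydrochloride | CON.Cl | starting material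
17 | Waltherione K | CCCCCCCC[C@H]1CC[C@@H](OC)c2c1c(=O)c(OC)c(C)n2OC | target

## Summary

Total steps: 8. Longest linear sequence: 8 (fully linear from 1).

Steps most likely to fail, with fallbacks:

1. **Step 6, facial selectivity of the octyl addition.** This is 1,4-induction from the α′-OMe; without effective chelation the OMe can sit axial and favour the trans adduct. Fallback: run the sequence from methyl (S)-glycidate with a bulky 6-silyloxy group, which should give the 3,6-trans adduct reliably. Then correct C8 at the bicyclic stage by desilylation, Mitsunobu inversion and O-methylation.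

2. **Step 7, ketene generation from the methyl ester and its capture by a hindered silyl enol ether.** Methanol recombination, enol ether cleavage or ketene dimerisation could dominate. Fallback: drop the ketene. C-acylate the step-6 magnesium enolate with a protected 2-methoxyacetoacetyl electrophile (for example the acid chloride of the 3-ketal), then close the 1,3,5-tricarbonyl to the same pyrone 15 by acid cyclodehydration.

3. **Step 8, O→N exchange on a fully substituted γ-pyrone with a weakly nucleophilic alkoxyamine.** Attack at a substituted α-carbon may be very slow. Fallback: do not aromatise in step 7. Treat the crude [4+2] adduct (a masked 1,3,5-triketone) with MeONH2·HCl so that nitrogen enters by carbonyl condensation and cyclodehydration, giving 17 without ring-opening an aromatic pyrone.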